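**Plan**

- Retrosynthesis (labdane numbering): the acetate and the C8=C17 methylene go first (acetylation, Wittig). Ring B is then cut at C6–C7 (aldol condensation of a C6 aldehyde with the C7 methyl of a C8 ketone), the side chain at C10–C9 (Michael addition to a nitroalkene), and ring A at C3–C4 and C5–C10 (Robinson annulation).
- Forward: ring A is built first, fused to a temporary five-membered lactone C4–C18(=O)–O–C6–C5 that the target does not contain. The C7–C9/C11–C16 piece from geranyl acetate is joined at C10, and ring B closes last at C6–C7.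
- Enabling feature: C18 (on C4) and C6 (on C5) sit on neighbouring ring-A carbons, so they can be tied as an (enol) lactone. That ring holds the C19 methyl axial, stores C6 as a masked aldehyde 1,5 to the C8 carbonyl, and is cleaved in the ring-B closure, which also frees the C18 acid.
- Stereochemistry: C4 from an enantioselective Michael addition; C10 from attack on the lactone-locked dienolate anti to the C19 methyl; C5 and C9 by equilibration in and after the ring-B closure; the 13E alkene is carried unchanged from geranyl acetate.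

Key step: step 8

Remark: all intermediates carry labdane atom numbers (C18 = carboxyl carbon on C4, C19 = methyl on C4, C20 = methyl on C10, C17 = methylene carbon on C8); C8 and C9 are carried as epimer mixtures from step 5 to step 7.
Assumption: 3-methyltetronic acid is taken as a commercial material, and of the two pseudo-enantiomeric cinchona catalysts the one that gives (R)-8 is used.

**Step 1**
Reactants: 1 geranyl acetate
Product: 2 (2E)-3-methyl-6-oxohex-2-en-1-yl acetate
Conditions: O3 (1.0 equiv), CH2Cl2/pyridine, −78 °C; then Me2S, −78 °C → rt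
Reagents that add atoms: ozone, [O-][O+]=O
Why: Chemoselective ozonolysis with reductive work-up should cleave the electron-rich 6,7-alkene in preference to the 2,3-alkene, which is deactivated by the allylic acetate and keeps its E geometry.

**Step 2**
Reactants: 2 (2E)-3-methyl-6-oxohex-2-en-1-yl acetate; 3 nitroethane
Product: 5 (2E,6E)-3-methyl-7-nitroocta-2,6-dien-1-yl acetate, via nitro alcohol 4 (not isolated)
Conditions: 1,1,3,3-tetramethylguanidine (10 mol %), THF, 0 °C; then MsCl, Et3N, CH2Cl2, −20 → 0 °C
Reagents that add atoms: none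
Why: A Henry addition followed by elimination of the derived mesylate should give the conjugated nitroalkene, whose geometry is of no consequence because both of its carbons are re-set later.

**Step 3**
Reactants: 6 3-methyltetronic acid; 7 ethyl vinyl ketone
Product: 8 (3R)-3-methyl-3-(3-oxopentyl)furan-2,4(3H,5H)-dione
Conditions: 9-O-(9-phenanthryl)cupreidine (10 mol %), CH2Cl2, −20 °C
Reagents that add atoms: none
Why: Cinchona-alkaloid-catalysed enantioselective Michael addition of a 2-substituted cyclic 1,3-dicarbonyl compound to a vinyl ketone should create the quaternary C4, the quinuclidinium/6'-hydroxyl pair binding tetronate and enone so that one enolate face is alkylated at carbon.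

**Step 4**
Reactants: 8 (3R)-3-methyl-3-(3-oxopentyl)furan-2,4(3H,5H)-dione
Product: 9 (7aR)-4,7a-dimethyl-7,7a-dihydro-2-benzofuran-1,5(3H,6H)-dione
Conditions: p-TsOH·H2O (10 mol %), toluene, reflux, azeotropic removal of water
Reagents that add atoms: none
Why: The aldol condensation that completes a Robinson annulation should join the ethyl-ketone methylene (C10) to the strained ring ketone (C5) and dehydrate to the C5=C10 enone, since the only other closure (C6 onto C1) gives a bridged ketol that reverts, and the quaternary C4 is not touched.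

**Step 5**
Reactants: 9 (7aR)-4,7a-dimethyl-7,7a-dihydro-2-benzofuran-1,5(3H,6H)-dione; 5 (2E,6E)-3-methyl-7-nitroocta-2,6-dien-1-yl acetate
Product: 11 (4R,7aR)-4-[(6E)-8-acetoxy-6-methyl-2-nitrooct-6-en-3-yl]-4,7a-dimethyl-6,7-dihydro-2-benzofuran-1,5(4H,7aH)-dione, via potassium dienolate 10 (not isolated)
Conditions: t-BuOK (1.05 equiv), THF, −78 → −30 °C; then 5, −78 °C; AcOH quench
Reagents that add atoms: none
Why: Deprotonation at C6 gives the extended dienolate, which should add through its α-carbon C10 to the nitroalkene (Michael addition, deconjugative α-alkylation of an enone) on the face anti to the C19 methyl, because the fused lactone holds C18 in the dienolate plane and C19 axial; this places C9 cis to C18 and leaves the C5=C6 enol lactone.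

**Step 6**
Reactants: 11 (4R,7aR)-4-[(6E)-8-acetoxy-6-methyl-2-nitrooct-6-en-3-yl]-4,7a-dimethyl-6,7-dihydro-2-benzofuran-1,5(4H,7aH)-dione
Product: 13 (4R,7aR)-4-[(6E)-8-acetoxy-6-methyl-2-nitrooct-6-en-3-yl]-4,7a-dimethyl-5,6,7,7a-tetrahydro-2-benzofuran-1(4H)-one, via tosylhydrazone 12 (not isolated)
Conditions: TsNHNH2, PPTS (cat.), THF, 50 °C; then catecholborane, CHCl3, 0 °C; then NaOAc·3H2O, reflux
Reagents that add atoms: none
Why: Reduction of the tosylhydrazone of the unconjugated C1 ketone with a borane hydride (a mild Wolff–Kishner-type deoxygenation) should give the C1 methylene without touching the nitro group, the acetate, the enol lactone or the alkenes, and removes the carbonyl that was needed only to make C10 nucleophilic.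

**Step 7**
Reactants: 13 (4R,7aR)-4-[(6E)-8-acetoxy-6-methyl-2-nitrooct-6-en-3-yl]-4,7a-dimethyl-5,6,7,7a-tetrahydro-2-benzofuran-1(4H)-one
Product: 15 (4R,7aR)-4-[(6E)-8-acetoxy-6-methyl-2-oxooct-6-en-3-yl]-4,7a-dimethyl-5,6,7,7a-tetrahydro-2-benzofuran-1(4H)-one, via potassium nitronate 14 (not isolated)
Conditions: t-BuOK (1.05 equiv), THF, −40 °C; then aq. TiCl3, NH4OAc (pH 5), 0 °C → rt
Reagents that add atoms: water, O
Why: A reductive Nef reaction, in which trivalent titanium reduces the nitronate to the imine that hydrolyses in the buffer, should turn C8 into the methyl ketone under conditions mild enough for the enol lactone and the acetate.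

**Step 8**
Reactants: 15 (4R,7aR)-4-[(6E)-8-acetoxy-6-methyl-2-oxooct-6-en-3-yl]-4,7a-dimethyl-5,6,7,7a-tetrahydro-2-benzofuran-1(4H)-one
Product: 18 (13E)-15-hydroxy-8-oxo-17-norlabda-6,13-dien-18-oic acid, via keto aldehyde acid 16 (not isolated), via aldol 17 (not isolated)
Conditions: KOH (6 equiv), H2O/1,4-dioxane (1:2), 0 → 70 °C; then 1 M HCl to pH 3
Reagents that add atoms: potassium hydroxide, [K+].[OH-]
Why: Hydroxide opens the enol lactone at C18 (acyl–oxygen cleavage), which frees the C18 carboxylate and the C6 aldehyde (16) and also removes the acetate; the methyl-ketone enolate (C7) then adds to C6 (17) and loss of water by E1cB gives the enone, so the temporary C18–O–C6 ring is spent in the operation that forms C6–C7. The closest known reaction type is the intramolecular aldol condensation of a 1,5-keto aldehyde (second stage of a Robinson annulation), here triggered by saponification of an enol ester. Ring B closes in the 6-(enolexo)-exo-trig mode and no other ring is formed. C5 and C9 are set under equilibrium control: C5 through the aldehyde enolate before closure and as the γ-position of the enone after it, which should favour the trans ring fusion (H5 anti to the C20 methyl), and C9, α' to the C8 carbonyl, should settle with its side chain equatorial, while the quaternary C4 and C10 cannot change. The step needs attack by the C7 (methyl) and not the C9 (methine) enolate, secured because only C7 reaches C6 through a six-membered ring, and it needs hydroxide to open the lactone before the ketone reacts elsewhere, secured by the activated enol-ester carbonyl.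

**Step 9**
Reactants: 18 (13E)-15-hydroxy-8-oxo-17-norlabda-6,13-dien-18-oic acid
Product: 19 (13E)-15-hydroxy-8-oxo-17-norlabd-13-en-18-oic acid
Conditions: Li (excess), NH3(l)/THF, −78 °C, 15 min; then solid NH4Cl
Reagents that add atoms: none
Why: Dissolving-metal reduction of the enone should give the C7 enolate and, after protonation, the saturated C8 ketone, the carboxylate, the alkoxide and the isolated trisubstituted alkene being inert and C5 and C9 not being involved.

**Step 10**
Reactants: 19 (13E)-15-hydroxy-8-oxo-17-norlabd-13-en-18-oic acid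
Product: 20 (13E)-15-hydroxylabda-8(17),13-dien-18-oic acid
Conditions: Ph3PCH3Br, t-BuOK (5 equiv each), toluene/THF, 70 °C
Reagents that add atoms: methyltriphenylphosphonium bromide, C[P+](c1ccccc1)(c1ccccc1)c1ccccc1.[Br-]
Why: Wittig methylenation with excess salt-free ylide (two equivalents are consumed by the acid and the alcohol) should convert the hindered C8 ketone into the exocyclic methylene, C9 staying in its stable equatorial configuration under the basic conditions.

**Step 11**
Reactants: 20 (13E)-15-hydroxylabda-8(17),13-dien-18-oic acid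
Product: 21 (13E)-15-acetoxylabda-8(17),13-dien-18-oic acid
Conditions: Ac2O, pyridine, DMAP (cat.), CH2Cl2, 0 °C → rt; then aq. NaHCO3, then dilute HCl
Reagents that add atoms: acetic anhydride, CC(=O)OC(C)=O
Why: Acylation of the primary allylic alcohol should give the acetate, and any mixed anhydride formed at the hindered C18 acid is hydrolysed in the aqueous work-up.

**Compound list**

1 | geranyl acetate, (2E)-3,7-dimethylocta-2,6-dien-1-yl acetate | CC(C)=CCC/C(C)=C/COC(C)=O | starting material
2 | (2E)-3-methyl-6-oxohex-2-en-1-yl acetate | O=CCC/C(C)=C/COC(C)=O | intermediate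
3 | nitroethane | CC[N+](=O)[O-] | starting material
4 | (2E)-6-hydroxy-3-methyl-7-nitrooct-2-en-1-yl acetate, mixture of diastereomers | CC([N+](=O)[O-])C(O)CC/C(C)=C/COC(C)=O | intermediate
5 | (2E,6E)-3-methyl-7-nitroocta-2,6-dien-1-yl acetate | [O-][N+](=O)/C(C)=C/CC/C(C)=C/COC(C)=O | intermediate
6 | 3-methyltetronic acid, 4-hydroxy-3-methylfuran-2(5H)-one | CC1=C(O)COC1=O | starting material
7 | ethyl vinyl ketone, pent-1-en-3-one | CCC(=O)C=C | starting material
8 | (3R)-3-methyl-3-(3-oxopentyl)furan-2,4(3H,5H)-dione | CCC(=O)CC[C@]1(C)C(=O)COC1=O | intermediate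
9 | (7aR)-4,7a-dimethyl-7,7a-dihydro-2-benzofuran-1,5(3H,6H)-dione (ring A enone fused to the C18–O–C6 lactone) | CC1=C2COC(=O)[C@]2(C)CCC1=O | intermediate
10 | potassium dienolate of 9 (C1 enolate, C10=C1 and C5=C6 double bonds) | [K+].[O-]C1=C(C)C2=COC(=O)[C@]2(C)CC1 | intermediate
11 | (4R,7aR)-4-[(6E)-8-acetoxy-6-methyl-2-nitrooct-6-en-3-yl]-4,7a-dimethyl-6,7-dihydro-2-benzofuran-1,5(4H,7aH)-dione, side chain cis to C18, C8/C9 epimer mixture | O=C1CC[C@@]2(C)C(=O)OC=C2[C@@]1(C)C(CC/C(C)=C/COC(C)=O)C(C)[N+](=O)[O-] | intermediate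
12 | C1 tosylhydrazone of 11 | Cc1ccc(cc1)S(=O)(=O)NN=C1CC[C@@]2(C)C(=O)OC=C2[C@@]1(C)C(CC/C(C)=C/COC(C)=O)C(C)[N+](=O)[O-] | intermediate
13 | (4R,7aR)-4-[(6E)-8-acetoxy-6-methyl-2-nitrooct-6-en-3-yl]-4,7a-dimethyl-5,6,7,7a-tetrahydro-2-benzofuran-1(4H)-one, C8/C9 epimer mixture | C1CC[C@@]2(C)C(=O)OC=C2[C@@]1(C)C(CC/C(C)=C/COC(C)=O)C(C)[N+](=O)[O-] | intermediate
14 | potassium nitronate of 13 | [K+].C1CC[C@@]2(C)C(=O)OC=C2[C@@]1(C)C(CC/C(C)=C/COC(C)=O)C(C)=[N+]([O-])[O-] | intermediate
15 | (4R,7aR)-4-[(6E)-8-acetoxy-6-methyl-2-oxooct-6-en-3-yl]-4,7a-dimethyl-5,6,7,7a-tetrahydro-2-benzofuran-1(4H)-one, C9 epimer mixture | C1CC[C@@]2(C)C(=O)OC=C2[C@@]1(C)C(CC/C(C)=C/COC(C)=O)C(C)=O | intermediate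
16 | 6,7-seco keto aldehyde acid: ring A with C4 (CH3, CO2H), C5 (H, CHO) and C10 (CH3, 1-acetyl-5-hydroxy-3-methylpent-3-enyl side chain), C5/C9 epimers | O=CC1[C@](C)(CCC[C@@]1(C)C(=O)O)C(CC/C(C)=C/CO)C(C)=O | intermediate
17 | (13E)-6,15-dihydroxy-8-oxo-17-norlabd-13-en-18-oic acid, C5/C6/C9 epimers | O=C1CC(O)C2[C@](C)(CCC[C@@]2(C)C(=O)O)C1CC/C(C)=C/CO | intermediate
18 | (13E)-15-hydroxy-8-oxo-17-norlabda-6,13-dien-18-oic acid | O=C1C=C[C@@H]2[C@](C)(CCC[C@@]2(C)C(=O)O)[C@H]1CC/C(C)=C/CO | intermediate
19 | (13E)-15-hydroxy-8-oxo-17-norlabd-13-en-18-oic acid | O=C1CC[C@@H]2[C@](C)(CCC[C@@]2(C)C(=O)O)[C@H]1CC/C(C)=C/CO | intermediate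
20 | (13E)-15-hydroxylabda-8(17),13-dien-18-oic acid | C=C1CC[C@@H]2[C@](C)(CCC[C@@]2(C)C(=O)O)[C@H]1CC/C(C)=C/CO | intermediate
21 | (13E)-15-acetoxylabda-8(17),13-dien-18-oic acid | C=C1CC[C@@H]2[C@](C)(CCC[C@@]2(C)C(=O)O)[C@H]1CC/C(C)=C/COC(C)=O | target

**Step count and risks**

Total step count: 11
Longest linear sequence: 9 steps (steps 3 to 11 from 6 and 7, or steps 1, 2 and 5 to 11 from 1)

Steps most likely to fail:

1. Step 5. The fully substituted dienolate carbon C10 may be too hindered to bond to the β-branched nitroalkene, so that the dienolate reacts through C6 instead or the nitroalkene is lost to retro-Michael reaction and oligomerization. The fallback sets out from 2 and 9 and returns at 15; it makes the same bond by a sigmatropic shift. Aldehyde 2 is extended with (triphenylphosphoranylidene)acetaldehyde to enal F1 and reduced (NaBH4, CeCl3·7H2O, MeOH) to allylic alcohol F2. Ketone 9 is converted with HC(OMe)3 and catalytic p-TsOH into methyl dienol ether F3. Heating F3 with F2 and a trace of propionic acid in xylene at 135 °C should exchange the ether to allyl dienol ether F4, which should undergo Claisen rearrangement in the same flask to ketone F5; the C10–C9 bond again forms anti to the C19 methyl, and C9 is left uncontrolled because step 8 corrects it. Deoxygenation at C1 as in step 6, through tosylhydrazone F6, should give enol lactone F7, and Wacker oxidation of its vinyl group (PdCl2, CuCl, O2, DMF/H2O) should give 15.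

2. Step 8. Ring closure may occur faster from the C5 epimer that leads to the cis-fused enone, and the hindered γ-hydrogen at C5 may then equilibrate too slowly. The fallback sets out from 15 and returns at 18; it fixes C5 by a kinetic hydrogen-atom transfer. Ketone 15 is converted (LiHMDS, TMSCl, THF, −78 °C) into silyl enol ether F8 and brominated with NBS to bromoketone F9. Slow addition of Bu3SnH/AIBN in benzene at 80 °C should bring about 6-endo-trig cyclization of the α-keto radical onto C6 of the enol lactone and reduction of the resulting C5 radical from the face anti to the C19 and C20 methyls, giving tricyclic lactone F10. DBU should then expel the C18 carboxylate from C6 (E1cB) to give enone acid F11, and K2CO3 in MeOH should remove the acetate and settle C9 to give 18.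

3. Step 3. The catalyst may not discriminate well enough between the two faces of the highly acidic tetronate, which would lower the enantiomeric purity of every later compound. The fallback sets out from 6 and 7 and returns at 8; it uses a stoichiometric chiral amine. Acid 6 is condensed with (S)-1-phenylethylamine (toluene, azeotropic removal of water) to enaminolactone F12, the amine enantiomer being the one that the usual model for such chiral secondary enamines assigns to the R product. Michael addition of F12 to 7 (THF, rt) should give imine F13, and 10% aqueous acetic acid should release 8 and the amine.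

**Further compounds**

F1 | step 5 | (2E,6E)-3-methyl-8-oxoocta-2,6-dien-1-yl acetate | O=C/C=C/CC/C(C)=C/COC(C)=O
F2 | step 5 | (2E,6E)-8-hydroxy-3-methylocta-2,6-dien-1-yl acetate | OC/C=C/CC/C(C)=C/COC(C)=O
F3 | step 5 | (7aR)-5-methoxy-4,7a-dimethyl-7,7a-dihydro-2-benzofuran-1(6H)-one, methyl dienol ether of 9 | COC1=C(C)C2=COC(=O)[C@]2(C)CC1
F4 | step 5 | allyl dienol ether of 9 with F2 | C1(OC/C=C/CC/C(C)=C/COC(C)=O)=C(C)C2=COC(=O)[C@]2(C)CC1
F5 | step 5 | (4R,7aR)-4-[(6E)-8-acetoxy-6-methylocta-1,6-dien-3-yl]-4,7a-dimethyl-6,7-dihydro-2-benzofuran-1,5(4H,7aH)-dione, C9 epimer mixture | O=C1CC[C@@]2(C)C(=O)OC=C2[C@@]1(C)C(C=C)CC/C(C)=C/COC(C)=O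
F6 | step 5 | C1 tosylhydrazone of F5 | Cc1ccc(cc1)S(=O)(=O)NN=C1CC[C@@]2(C)C(=O)OC=C2[C@@]1(C)C(C=C)CC/C(C)=C/COC(C)=O
F7 | step 5 | (4R,7aR)-4-[(6E)-8-acetoxy-6-methylocta-1,6-dien-3-yl]-4,7a-dimethyl-5,6,7,7a-tetrahydro-2-benzofuran-1(4H)-one | C1CC[C@@]2(C)C(=O)OC=C2[C@@]1(C)C(C=C)CC/C(C)=C/COC(C)=O
F8 | step 8 | trimethylsilyl enol ether of 15 at C7=C8 | C1CC[C@@]2(C)C(=O)OC=C2[C@@]1(C)C(CC/C(C)=C/COC(C)=O)C(=C)O[Si](C)(C)C
F9 | step 8 | C7 bromomethyl ketone of 15 | C1CC[C@@]2(C)C(=O)OC=C2[C@@]1(C)C(CC/C(C)=C/COC(C)=O)C(=O)CBr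
F10 | step 8 | (13E)-15-acetoxy-8-oxo-17-norlabd-13-en-18,6-olide, C6/C9 epimers | O=C1CC3[C@@H]2[C@](C)(CCC[C@@]2(C)C(=O)O3)C1CC/C(C)=C/COC(C)=O
F11 | step 8 | (13E)-15-acetoxy-8-oxo-17-norlabda-6,13-dien-18-oic acid, C9 epimers | O=C1C=C[C@@H]2[C@](C)(CCC[C@@]2(C)C(=O)O)C1CC/C(C)=C/COC(C)=O
F12 | step 3 | 3-methyl-4-{[(1S)-1-phenylethyl]amino}furan-2(5H)-one | CC1=C(N[C@@H](C)c2ccccc2)COC1=O
F13 | step 3 | (3R)-3-methyl-3-(3-oxopentyl)-4-{[(1S)-1-phenylethyl]imino}oxolan-2-one | CCC(=O)CC[C@]1(C)C(=N[C@@H](C)c2ccccc2)COC1=O
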